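All runs stem from a simulated flask from invented constants; scatter was added.

Count a flask's time in substrate half-lives before you reckon any yield.

| flask | substrate | gas phase | remark | time |
|---|---|---|---|---|
| dawn | 0.014 M | 0.83 mM (held) | run made earlier |  |
| noon | 0.022 M | 0.83 mM (held) | run made earlier |  |
| Saturday's | 0.010 M | 0.83 mM (held) |  | 1.0 h |
| Sunday's | 0.010 M | 0.83 mM (held) |  | 3.0 h |

| run | time / min | target / % | substrate / % |
|---|---|---|---|
| dawn | 4.00 | 5 | 78 |
| dawn | 8.00 | 4 | 67 |
| dawn | 15.0 | 16 | 52 |
| dawn | 25.0 | 20 | 34 |
| dawn | 50.0 | 27 | 16 |
| noon | 4.00 | 0 | 75 |
| noon | 8.00 | 7 | 61 |
| noon | 15.0 | 11 | 40 |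
| noon | 25.0 | 15 | 28 |
| noon | 50.0 | 22 | 10 |

(standard deviation of a reading: 2 percentage points)

* which of the two there is more of at the end, Saturday's (target / over-reaction product)
* which of the two there is more of at the end, Sunday's (target / over-reaction product)
* final target, as a percentage of the substrate charged, in Saturday's
* final target, as a percentage of the substrate charged, in Sunday's

- the numbers in the tables scatter by 2 percentage points (one standard deviation)
- at the start none of the gas phase is in solution

1. Between its first and last readings, the dawn run took substrate from 78% to 16%. From this I read a substrate half-life, the time in which a first-order fall halves what is left, of 20.1 min. The noon run gave a shorter 15.8 min, but I kept dawn's value because its charge lay nearer Saturday's.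

2. I began with the main step by itself, so that spent substrate was target. Saturday's 1.0 h was 2.98 half-lives, which by this count left 12.7% substrate and gave 87.3% target. Sunday's 3.0 h was 8.94 half-lives, which by this count left 0.203% substrate.

3. Then I added the side losses. At the last reading of the dawn run, 27% target stood against 84.0% substrate spent, a selectivity, as read, of 32.1%. With that reading my estimate came down to 28.1% for Saturday's and 32.1% for Sunday's.

4. Last I added the target's own reaction on to over-reaction product. Dawn's target was still rising at its last reading, so I could read no rate for this loss. By my count, target in Sunday's flask stood for its last 2.00 h with under 12.7% substrate to feed it. I therefore kept 28.1% as my estimate for Saturday's and held 32.1% as my estimate for Sunday's before this loss, whose size I could not read.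

5. The forecast gave 29% target for Saturday's (24% to 35%) and 32% for Sunday's (22% to 40%), with over-reaction product ahead on Saturday's and over-reaction product ahead on Sunday's. On the loss it said: “Slow target loss can't be excluded, so I shade Sunday's down.”

6. Saturday's flask gave 31.2% target and 18.3% over-reaction product, so target led. Sunday's flask gave 2.73% target and 57.1% over-reaction product, so over-reaction product led, and its target lay 29 percentage points below the forecast.

    substrate + dissolved gas → target (k = 1.30 /M/s)
    2 substrate → homo dimer (k = 0.0260 /M/s)
    dissolved gas + target → over-reaction product (k = 0.630 /M/s)
    gas phase ⇌ dissolved gas, rate k4*(csat - [dissolved gas]) (kL = 0.00390 /s)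

In Sunday's flask at 0.834 h, which is 2.49 half-lives, the step making target took dissolved gas at 1.0 times the rate of the step from target to over-reaction product. At 3.00 h, 8.94 half-lives, that ratio was 0.019.

Sunday's flask read at 80 min is 3.97 half-lives, which by the count leaves 6.38% substrate. The computed flask held 4.97% substrate, 26.3% target and 28.6% over-reaction product.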